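**Retrosynthetic overview**
1. The target is the 2,3-cis,2'',3''-cis 3,3''-biflavanone (2R,3R,2''R,3''R). Its two C3–H bonds are made last, by kinetic protonation of the bis(silyl enol ether) of the 1,4-diketone, which resets C3 and C3'' whatever their configuration.
2. Key disconnection C3–C3'': two complete (2R)-flavanones are joined late, one as a trivalent-iodine enolonium species (C3'' electrophilic), the other as its silyl enol ether (C3 nucleophilic).
3. Both flavanones come from one intermediate, (2R)-isosakuranetin; the unit B flavanone is its 7-O-methyl ether.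
4. C2 and C2'' are set once, by enantioselective Pd-catalysed 1,4-addition of 4-methoxyphenylboronic acid to 5,7-dihydroxychromone.
5. Ring order: rings A and C are bought as the chromone, ring B is attached in step 1, then the two units are joined; no ring is formed afterwards.

Assumption: the SMILES is read as (2R,3R,2''R,3''R), i.e. H-2/H-3 cis in both pyranone rings; unit A is the 5,7-dihydroxy half (C2, C3), unit B the 5''-hydroxy-7''-methoxy half (C2'', C3''); 5,7-dihydroxychromone is taken as purchasable.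

**Route**

Step 1
Reactants: 1 5,7-dihydroxy-4H-chromen-4-one; 2 4-methoxyphenylboronic acid (2 equiv)
Product: 3 (2R)-5,7-dihydroxy-2-(4-methoxyphenyl)chroman-4-one [(R)-isosakuranetin]
Conditions: Pd(OCOCF3)2 (5 mol %), (S)-4-tert-butyl-2-(pyridin-2-yl)-4,5-dihydrooxazole (6 mol %), NH4PF6 (30 mol %), H2O (5 equiv), ClCH2CH2Cl, 60 °C
Reagents that add atoms: none
Why: Enantioselective Pd-catalysed conjugate arylation of the chromone C2=C3 bond (aryl transfer to divalent palladium, carbopalladation, protonolysis) under base-free conditions that keep the phenols protonated and do not open the flavanone; the ligand blocks one face so the aryl group enters to give 2R (sense taken by analogy with cyclic enones, the antipodal ligand is used if it proves opposite).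

Step 2
Reactants: 3 (R)-isosakuranetin
Product: 4 (2R)-5-hydroxy-7-methoxy-2-(4-methoxyphenyl)chroman-4-one
Conditions: Me3SiCHN2 (1.1 equiv), MeOH/PhMe 1:4, 0 °C → rt
Reagents that add atoms: trimethylsilyldiazomethane, C[Si](C)(C)C=[N+]=[N-]
Why: Diazoalkane O-methylation of the most acidic phenol (7-OH, vinylogous acid), while the 5-OH is chelated to C4=O and inert; neutral conditions avoid the base-induced chalcone ring opening that would racemise C2.

Step 3
Reactants: 3 (R)-isosakuranetin
Product: 5 (2R)-2-(4-methoxyphenyl)-4,5,7-tris(trimethylsilyloxy)-2H-chromene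
Conditions: Me3SiOTf (3.5 equiv), Et3N (5 equiv), CH2Cl2, 0 °C → rt; non-aqueous work-up, used crude
Reagents that add atoms: trimethylsilyl triflate, C[Si](C)(C)OS(=O)(=O)C(F)(F)F
Why: Phenol silylation plus soft enolisation (O-silylation of the ketone, then loss of H-3 to the amine) gives the silyl enol ether without a free enolate, so there is no E1cB ring opening and C2 is untouched.

Step 4
Reactants: 4 (2R)-5-hydroxy-7-methoxy-2-(4-methoxyphenyl)chroman-4-one
Product: 6 (2R)-7-methoxy-2-(4-methoxyphenyl)-4,5-bis(trimethylsilyloxy)-2H-chromene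
Conditions: Me3SiOTf (2.4 equiv), Et3N (4 equiv), CH2Cl2, 0 °C → rt; non-aqueous work-up, used crude
Reagents that add atoms: trimethylsilyl triflate, C[Si](C)(C)OS(=O)(=O)C(F)(F)F
Why: Same soft enolisation/silylation as step 3; C2 is untouched.

Step 5
Reactants: 6 (2R)-7-methoxy-2-(4-methoxyphenyl)-4,5-bis(trimethylsilyloxy)-2H-chromene (1.0 equiv); 5 (2R)-2-(4-methoxyphenyl)-4,5,7-tris(trimethylsilyloxy)-2H-chromene (1.5 equiv)
Product: 9 (2R,3S,2''R,3''S)-5,5'',7-trihydroxy-7''-methoxy-2,2''-bis(4-methoxyphenyl)-3,3''-bichroman-4,4''-dione (both rings 2,3-trans), via O-iodanyl enolate 7 (not isolated), via tris-silylated diketone 8 (not isolated)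
Conditions: PhI(OH)OTs (1.2 equiv), BF3·OEt2 (1.5 equiv, activator), CH2Cl2, −78 °C; add 6, 5 min; add 5, −78 → −40 °C; aq. citric acid/MeOH work-up
Reagents that add atoms: none
Why: Enolonium (umpoled enolate) cross-coupling: the activated iodane turns 6 into the O-bound λ3-iodanyl enolate 7, whose C3'' is electrophilic; silyl enol ether 5 attacks it with loss of PhI, joining two natively nucleophilic α-carbons as a 1,4-diketone. Each bond forms anti to the neighbouring 2-aryl group, so the trans,trans isomer is expected, but C3 and C3'' are reset in step 6 and C2, C2'' are not touched.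

Step 6
Reactants: 9 trans,trans-biflavanone (any C3/C3'' epimers included)
Product: 11 (2R,3R,2''R,3''R)-5,5'',7-trihydroxy-7''-methoxy-2,2''-bis(4-methoxyphenyl)-3,3''-bichroman-4,4''-dione (both rings 2,3-cis; the target), via pentasilyl bis-enol ether 10 (not isolated)
Conditions: Me3SiOTf (7 equiv), Et3N (10 equiv), ClCH2CH2Cl, 0 → 40 °C, dark; evaporate; n-Bu4NF/AcOH 1:2 (6 equiv), THF, −78 → −30 °C
Reagents that add atoms: none
Why: Soft enolisation followed by kinetic (Zimmerman-type) protonation: both ketones become silyl enol ethers, erasing C3 and C3''; fluoride-triggered protodesilylation at low temperature delivers each proton to the enol face opposite the pseudoaxial 2-aryl group. The 3,3''-bond therefore ends up cis to both aryl groups (3R,3''R), and the ArO–SiMe3 groups fall off in the same operation.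

**Compound list**
1 | 5,7-dihydroxy-4H-chromen-4-one | O=c1ccoc2cc(O)cc(O)c12 | starting material
2 | 4-methoxyphenylboronic acid | COc1ccc(B(O)O)cc1 | starting material
3 | (2R)-5,7-dihydroxy-2-(4-methoxyphenyl)chroman-4-one | COc1ccc([C@@H]2Oc3cc(O)cc(O)c3C(=O)C2)cc1 | intermediate
4 | (2R)-5-hydroxy-7-methoxy-2-(4-methoxyphenyl)chroman-4-one | COc1ccc([C@@H]2Oc3cc(OC)cc(O)c3C(=O)C2)cc1 | intermediate
5 | (2R)-2-(4-methoxyphenyl)-4,5,7-tris(trimethylsilyloxy)-2H-chromene | COc1ccc([C@@H]2Oc3cc(O[Si](C)(C)C)cc(O[Si](C)(C)C)c3C(O[Si](C)(C)C)=C2)cc1 | intermediate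
6 | (2R)-7-methoxy-2-(4-methoxyphenyl)-4,5-bis(trimethylsilyloxy)-2H-chromene | COc1ccc([C@@H]2Oc3cc(OC)cc(O[Si](C)(C)C)c3C(O[Si](C)(C)C)=C2)cc1 | intermediate
7 | [(2R)-7-methoxy-2-(4-methoxyphenyl)-5-(trimethylsilyloxy)-2H-chromen-4-yl]oxy(phenyl)(tosyloxy)-λ3-iodane (O-bound enolonium species from 6) | COc1ccc([C@@H]2Oc3cc(OC)cc(O[Si](C)(C)C)c3C(OI(c3ccccc3)OS(=O)(=O)c3ccc(C)cc3)=C2)cc1 | intermediate
8 | (2R,3S,2''R,3''S)-7''-methoxy-2,2''-bis(4-methoxyphenyl)-5,5'',7-tris(trimethylsilyloxy)-3,3''-bichroman-4,4''-dione (both rings trans) | COc1ccc([C@@H]2Oc3cc(O[Si](C)(C)C)cc(O[Si](C)(C)C)c3C(=O)[C@H]2[C@@H]2C(=O)c3c(O[Si](C)(C)C)cc(OC)cc3O[C@H]2c2ccc(OC)cc2)cc1 | intermediate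
9 | (2R,3S,2''R,3''S)-5,5'',7-trihydroxy-7''-methoxy-2,2''-bis(4-methoxyphenyl)-3,3''-bichroman-4,4''-dione (both rings trans) | COc1ccc([C@@H]2Oc3cc(O)cc(O)c3C(=O)[C@H]2[C@@H]2C(=O)c3c(O)cc(OC)cc3O[C@H]2c2ccc(OC)cc2)cc1 | intermediate
10 | 7''-methoxy-2,2''-bis(4-methoxyphenyl)-4,4'',5,5'',7-pentakis(trimethylsilyloxy)-2H,2''H-3,3''-bichromene (CIP 2S,2''S; same spatial arrangement at C2, C2'' as in 9, the descriptor changes because C3 now outranks the aryl group) | COc1ccc([C@@H]2Oc3cc(O[Si](C)(C)C)cc(O[Si](C)(C)C)c3C(O[Si](C)(C)C)=C2C2=C(O[Si](C)(C)C)c3c(O[Si](C)(C)C)cc(OC)cc3O[C@H]2c2ccc(OC)cc2)cc1 | intermediate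
11 | (2R,3R,2''R,3''R)-5,5'',7-trihydroxy-7''-methoxy-2,2''-bis(4-methoxyphenyl)-3,3''-bichroman-4,4''-dione (both rings cis) | COc1ccc([C@@H]2Oc3cc(O)cc(O)c3C(=O)[C@@H]2[C@H]2C(=O)c3c(O)cc(OC)cc3O[C@H]2c2ccc(OC)cc2)cc1 | target

**Totals and risks**
Total steps: 6. Longest linear sequence: 5 (steps 1, 2, 4, 5, 6).

Steps most likely to fail:

1. Step 5. The enolonium 7 carries an anisyl group next to the electrophilic carbon and could lose PhI by 1,2-aryl shift (isoflavone) or by elimination (flavone) before 5 attacks; the bond formed is also tertiary–tertiary. Fallback, setting out from 6 and coming back at 8: 6 is brominated (N-bromosuccinimide, THF, −78 °C) to the 2,3-trans 3-bromoflavanone F1. Blue-light irradiation of F1 and 5 with tris(2-phenylpyridinato)iridium, fac-Ir(C11H8N)3 (1 mol %), in MeCN generates the electrophilic C3'' α-keto radical, which adds to the silyl enol ether; oxidation of the adduct radical and loss of the silyl group give 8, hydrolysed to 9 as in step 5. No cationic C3'' is involved, so the aryl shift is avoided.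

2. Step 6. Double enolisation of the hindered diketone may stall, or protonation may leak to the trans isomers. Fallback, setting out from 10 and coming back at 11: 10 is oxidised (DDQ, CH2Cl2, −40 °C, then aq. citric acid/MeOH) to the (E)-ene-dione F2. In the E isomer of this homochiral compound both 2-aryl groups lie on the same alkene face, so hydrogenation (H2 1 atm, palladium on carbon Pd/C, EtOAc, 0 °C) adds both hydrogens syn from the opposite face and gives 11 directly.

3. Step 1. The free 7-OH may lower rate or ee, and the electron-rich boronic acid can protodeboronate. Fallback, setting out from 1 and coming back at 3: 1 is silylated at O-7 (i-Pr3SiCl, imidazole, DMF) to the 7-silyloxychromone F3. Rh-catalysed asymmetric 1,4-addition of 2 ([Rh(OH)(cod)]2, cod = 1,5-cyclooctadiene, with the antipode of an electron-poor atropisomeric bisphosphine that gives 2R, PhMe/H2O, rt) gives the flavanone F4, and HF·pyridine in THF returns 3.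

**Further compounds**
F1 | step 5 | 3-bromo-7-methoxy-2-(4-methoxyphenyl)-5-(trimethylsilyloxy)chroman-4-one, 2,3-trans (CIP 2S,3S; C2 spatially as in 6) | COc1ccc([C@@H]2Oc3cc(OC)cc(O[Si](C)(C)C)c3C(=O)[C@H]2Br)cc1
F2 | step 6 | (E)-5,5'',7-trihydroxy-7''-methoxy-2,2''-bis(4-methoxyphenyl)-3,3''-bichromanylidene-4,4''-dione (CIP 2S,2''S; C2, C2'' spatially as in 9) | COc1ccc([C@@H]2Oc3cc(O)cc(O)c3C(=O)/C2=C2/C(=O)c3c(O)cc(OC)cc3O[C@H]2c2ccc(OC)cc2)cc1
F3 | step 1 | 5-hydroxy-7-(triisopropylsilyloxy)-4H-chromen-4-one | O=c1ccoc2cc(O[Si](C(C)C)(C(C)C)C(C)C)cc(O)c12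
F4 | step 1 | (2R)-5-hydroxy-2-(4-methoxyphenyl)-7-(triisopropylsilyloxy)chroman-4-one | COc1ccc([C@@H]2Oc3cc(O[Si](C(C)C)(C(C)C)C(C)C)cc(O)c3C(=O)C2)cc1
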